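**Strategy.** The enolised 1,3-diketone (C(=O)–CH=C(OH)) at the centre of the heptadienone chain is treated as a ring-opened isoxazole, and the chain is cut between the feruloyl carbonyl carbon and the central CH. A copper-catalysed nitrile oxide–alkyne cycloaddition joins the dipole from coniferaldehyde oxime to a terminal enyne that already carries the guaiacyl ether of the oxidised bisabolane cyclohexene, forming that C–C bond and the ring C–O bond in one operation. The resulting 3,5-distyrylisoxazole is a masked diketone that N–O scission and hydrolysis unveil. The enyne fragment comes from an organocatalytic Robinson annulation and a palladium-catalysed cis-1,4 opening of a vinyl epoxide by a phenol.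

Key step: step 13

Remark: the target is written as one enol of a 1,3-diketone; the enol forms interconvert rapidly, so releasing the diketone in the last step gives the target as drawn.

**Step 1**
Reactants: 1 (3R)-5-methoxy-3-methyl-5-oxopentanoic acid
Product: 2 methyl (3R)-5-hydroxy-3-methylpentanoate
Conditions: BH3·SMe2, THF, 0 °C → rt; MeOH quench
Reagents that add atoms: none
Why: Borane reduces the free carboxylic acid through an acyloxyborane much faster than the methyl ester, so only the acid arm becomes CH2OH and the (3R) centre is untouched (chemoselective borane reduction).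

**Step 2**
Reactants: 2 methyl (3R)-5-hydroxy-3-methylpentanoate
Product: 3 methyl (3R)-3-methyl-5-oxopentanoate
Conditions: PhI(OAc)2, TEMPO (10 mol %), CH2Cl2, rt
Reagents that add atoms: none
Why: The oxoammonium-mediated oxidation should stop at the aldehyde and leave the ester and the β-stereocentre unaffected (TEMPO oxidation).

**Step 3**
Reactants: 3 methyl (3R)-3-methyl-5-oxopentanoate; 4 methyl vinyl ketone
Product: 6 methyl (3S)-3-[(1R)-4-oxocyclohex-2-en-1-yl]butanoate, via keto aldehyde 5 (not isolated)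
Conditions: 4 (1.5 equiv), (R)-2-[methoxy(diphenyl)methyl]pyrrolidine (10 mol %), ethyl 3,4-dihydroxybenzoate (20 mol %), neat, 4 °C; volatiles removed; then LiOH·H2O (0.3 equiv), i-PrOH, rt
Reagents that add atoms: none
Why: The (R)-diarylprolinol ether shields one face of the (E)-enamine of 3, so the asymmetric Michael addition to 4 should set the new α-centre as (4R) under catalyst control, and LiOH then closes the ring by intramolecular aldol condensation of the methyl ketone onto the aldehyde (Robinson annulation).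

**Step 4**
Reactants: 6 methyl (3S)-3-[(1R)-4-oxocyclohex-2-en-1-yl]butanoate
Product: 7 methyl (3S)-3-[(1R)-4-(trifluoromethanesulfonyloxy)cyclohexa-2,4-dien-1-yl]butanoate
Conditions: LDA (1.05 equiv), THF, −78 °C; then PhNTf2, −78 → 0 °C
Reagents that add atoms: N-phenylbis(trifluoromethanesulfonimide), O=S(=O)(N(c1ccccc1)S(=O)(=O)C(F)(F)F)C(F)(F)F
Why: Kinetic deprotonation at the α′-CH2 of the enone, which is more acidic than the ester α-CH2, gives the cross-conjugated dienolate that is O-sulfonylated to the 2-triflyloxy-1,3-diene without touching a stereocentre (enol triflate formation).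

**Step 5**
Reactants: 7 methyl (3S)-3-[(1R)-4-(trifluoromethanesulfonyloxy)cyclohexa-2,4-dien-1-yl]butanoate
Product: 8 methyl (3S)-3-[(1R)-4-methylcyclohexa-2,4-dien-1-yl]butanoate
Conditions: MeMgBr, Fe(acac)3 (5 mol %), THF/NMP, −30 °C
Reagents that add atoms: methylmagnesium bromide, C[Mg]Br
Why: Iron-catalysed Kumada-type coupling of the alkenyl triflate should be faster than Grignard addition to the ester at low temperature and installs the ring methyl group with the 1,3-diene already in place.

**Step 6**
Reactants: 8 methyl (3S)-3-[(1R)-4-methylcyclohexa-2,4-dien-1-yl]butanoate; 9 (2-methylprop-1-en-1-yl)magnesium bromide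
Product: 11 (6S)-2-methyl-6-[(1R)-4-methylcyclohexa-2,4-dien-1-yl]hept-2-en-4-one, via N-methoxy-N-methylamide 10 (not isolated)
Conditions: MeNHOMe·HCl, i-PrMgCl, THF, −20 °C; then 9, −20 → 0 °C; NH4Cl (aq.)
Reagents that add atoms: none
Why: The ester is converted in situ into the N-methoxy-N-methylamide, whose magnesium chelate accepts one equivalent of 9 and releases the β,β-dimethyl enone only on work-up (Weinreb ketone synthesis).

**Step 7**
Reactants: 11 (6S)-2-methyl-6-[(1R)-4-methylcyclohexa-2,4-dien-1-yl]hept-2-en-4-one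
Product: 12 (6S)-2-methyl-6-[(1R,4R,6S)-1-methyl-7-oxabicyclo[4.1.0]hept-2-en-4-yl]hept-2-en-4-one
Conditions: mCPBA (1.0 equiv), NaHCO3 (aq.)/CH2Cl2, 0 °C; used crude
Reagents that add atoms: 3-chloroperbenzoic acid, O=C(OO)c1cccc(Cl)c1
Why: The peracid should select the electron-rich trisubstituted diene alkene over the disubstituted one and the enone, and approach anti to the pseudo-axial side chain, setting the two epoxide centres as (1R,6S) (Prilezhaev epoxidation).

**Step 8**
Reactants: 13 vanillin
Product: 14 4-(tert-butyldimethylsilyloxy)-3-methoxybenzaldehyde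
Conditions: TBSCl, imidazole, DMF, rt
Reagents that add atoms: tert-butyldimethylsilyl chloride, CC(C)(C)[Si](C)(C)Cl
Why: Silylation masks the acidic phenol so that the aldehyde keeps its electrophilicity in the olefination (silyl ether formation).

**Step 9**
Reactants: 14 4-(tert-butyldimethylsilyloxy)-3-methoxybenzaldehyde; 15 diethyl [3-(trimethylsilyl)prop-2-yn-1-yl]phosphonate
Product: 16 tert-butyl{2-methoxy-4-[(1E)-4-(trimethylsilyl)but-1-en-3-yn-1-yl]phenoxy}dimethylsilane
Conditions: 15, LiHMDS, THF, −78 °C; then 14, −78 → 0 °C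
Reagents that add atoms: none
Why: Horner–Wadsworth–Emmons olefination with the lithiated propargylic phosphonate should give the conjugated enyne with the thermodynamically preferred (E) geometry.

**Step 10**
Reactants: 16 tert-butyl{2-methoxy-4-[(1E)-4-(trimethylsilyl)but-1-en-3-yn-1-yl]phenoxy}dimethylsilane
Product: 17 2-methoxy-4-[(1E)-but-1-en-3-yn-1-yl]phenol
Conditions: Bu4NF (2.2 equiv), THF, 0 °C; NH4Cl (aq.)
Reagents that add atoms: none
Why: Fluoride cleaves the aryl silyl ether and the alkynyl C–Si bond in one operation and leaves the (E)-enyne intact (desilylation).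

**Step 11**
Reactants: 12 (6S)-2-methyl-6-[(1R,4R,6S)-1-methyl-7-oxabicyclo[4.1.0]hept-2-en-4-yl]hept-2-en-4-one; 17 2-methoxy-4-[(1E)-but-1-en-3-yn-1-yl]phenol
Product: 18 (6S)-6-[(1R,2R,5S)-2-{4-[(1E)-but-1-en-3-yn-1-yl]-2-methoxyphenoxy}-5-hydroxy-4-methylcyclohex-3-en-1-yl]-2-methylhept-2-en-4-one
Conditions: Pd(PPh3)4 (5 mol %), THF, 0 °C → rt; 12 added slowly to 17 and catalyst
Reagents that add atoms: none
Why: Zerovalent palladium ionises the allylic epoxide C–O bond with inversion and the phenoxide attacks the distal, less hindered allyl terminus anti to the metal, so net retention places the aryloxy group cis to the hydroxyl and trans to the side chain and sets the (2R) centre (Tsuji–Trost opening of a vinyl epoxide).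

**Step 12**
Reactants: 19 coniferaldehyde
Product: 20 (1E,2E)-3-(4-hydroxy-3-methoxyphenyl)prop-2-enal oxime
Conditions: NH2OH·HCl, NaOAc, EtOH/H2O, rt
Reagents that add atoms: hydroxylamine hydrochloride, Cl.NO
Why: Buffered condensation of the enal with hydroxylamine gives the conjugated aldoxime and leaves the phenol and the (E)-alkene untouched (oxime formation).

**Step 13**
Reactants: 20 (1E,2E)-3-(4-hydroxy-3-methoxyphenyl)prop-2-enal oxime; 18 (6S)-6-[(1R,2R,5S)-2-{4-[(1E)-but-1-en-3-yn-1-yl]-2-methoxyphenoxy}-5-hydroxy-4-methylcyclohex-3-en-1-yl]-2-methylhept-2-en-4-one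
Product: 23 (6S)-6-[(1R,2R,5S)-5-hydroxy-2-{4-[(E)-2-{3-[(E)-2-(4-hydroxy-3-methoxyphenyl)ethenyl]-1,2-oxazol-5-yl}ethenyl]-2-methoxyphenoxy}-4-methylcyclohex-3-en-1-yl]-2-methylhept-2-en-4-one, via hydroximoyl chloride 21 (not isolated), via nitrile oxide 22 (not isolated)
Conditions: 20, NCS, DMF, 0 °C → rt; crude solution added over 4 h to 18, CuSO4·5H2O (5 mol %), sodium ascorbate (20 mol %), KHCO3, t-BuOH/THF/H2O, rt
Reagents that add atoms: none
Why: NCS chlorinates aldoxime 20 at carbon to give 21, KHCO3 eliminates HCl to release nitrile oxide 22, and the copper acetylide formed from 18 and monovalent copper (CuSO4 reduced by sodium ascorbate) adds through its terminal carbon to the dipole carbon, after which the oxygen closes onto the internal alkyne carbon and protonolysis frees the isoxazole. The closest known reaction type is the copper-catalysed nitrile oxide–alkyne 1,3-dipolar cycloaddition (Huisgen type). The five-membered isoxazole ring is closed in a stepwise formal [3+2] mode, C–C bond first and C–O bond second. No stereocentre is created, and the four stereocentres of the cyclohexene fragment and all (E)-alkenes are remote from the reaction in a near-neutral medium at room temperature. The step needs 3,5-regioselectivity and chemoselectivity for the alkyne over the C=C bonds, the enone, the free alcohol and the phenols; both follow from the acetylide pathway, which only the terminal alkyne can enter, and slow release of 22 limits its dimerisation. The isoxazole so formed holds both carbonyl carbons and the central CH of the diketone in masked form.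

**Step 14**
Reactants: 23 (6S)-6-[(1R,2R,5S)-5-hydroxy-2-{4-[(E)-2-{3-[(E)-2-(4-hydroxy-3-methoxyphenyl)ethenyl]-1,2-oxazol-5-yl}ethenyl]-2-methoxyphenoxy}-4-methylcyclohex-3-en-1-yl]-2-methylhept-2-en-4-one
Product: 25 bisabolocurcumin ether, via enaminone 24 (not isolated)
Conditions: Mo(CO)6, MeCN/H2O, 80 °C; then oxalic acid (aq.), THF, rt
Reagents that add atoms: water, O
Why: Mo(CO)6 should cleave the weak N–O bond reductively without reducing alkenes or ketones to give the hydrogen-bonded (Z)-β-amino enone, whose vinylogous amide is hydrolysed by dilute acid too weak to ionise the allylic aryl ether, releasing the enolised 1,3-diketone with no stereocentre involved (isoxazole unmasking).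

**Compound list**

1 | (3R)-5-methoxy-3-methyl-5-oxopentanoic acid ((R)-methyl hydrogen 3-methylglutarate) | OC(=O)C[C@@H](C)CC(=O)OC | starting material
2 | methyl (3R)-5-hydroxy-3-methylpentanoate | OCC[C@@H](C)CC(=O)OC | intermediate
3 | methyl (3R)-3-methyl-5-oxopentanoate | O=CC[C@@H](C)CC(=O)OC | intermediate
4 | methyl vinyl ketone | C=CC(C)=O | starting material
5 | methyl (3S,4R)-4-formyl-3-methyl-7-oxooctanoate | CC(=O)CC[C@@H](C=O)[C@@H](C)CC(=O)OC | intermediate
6 | methyl (3S)-3-[(1R)-4-oxocyclohex-2-en-1-yl]butanoate | O=C1CC[C@@H](C=C1)[C@@H](C)CC(=O)OC | intermediate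
7 | methyl (3S)-3-[(1R)-4-(trifluoromethanesulfonyloxy)cyclohexa-2,4-dien-1-yl]butanoate | O=S(=O)(OC1=CC[C@@H](C=C1)[C@@H](C)CC(=O)OC)C(F)(F)F | intermediate
8 | methyl (3S)-3-[(1R)-4-methylcyclohexa-2,4-dien-1-yl]butanoate | CC1=CC[C@@H](C=C1)[C@@H](C)CC(=O)OC | intermediate
9 | (2-methylprop-1-en-1-yl)magnesium bromide | CC(C)=C[Mg]Br | starting material
10 | (3S)-N-methoxy-N-methyl-3-[(1R)-4-methylcyclohexa-2,4-dien-1-yl]butanamide | CC1=CC[C@@H](C=C1)[C@@H](C)CC(=O)N(C)OC | intermediate
11 | (6S)-2-methyl-6-[(1R)-4-methylcyclohexa-2,4-dien-1-yl]hept-2-en-4-one (α-turmerone) | CC1=CC[C@@H](C=C1)[C@@H](C)CC(=O)C=C(C)C | intermediate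
12 | (6S)-2-methyl-6-[(1R,4R,6S)-1-methyl-7-oxabicyclo[4.1.0]hept-2-en-4-yl]hept-2-en-4-one (epoxide oxygen anti to the side chain) | CC(C)=CC(=O)C[C@H](C)[C@@H]1C=C[C@@]2(C)O[C@H]2C1 | intermediate
13 | vanillin | COc1cc(C=O)ccc1O | starting material
14 | 4-(tert-butyldimethylsilyloxy)-3-methoxybenzaldehyde | COc1cc(C=O)ccc1O[Si](C)(C)C(C)(C)C | intermediate
15 | diethyl [3-(trimethylsilyl)prop-2-yn-1-yl]phosphonate | CCOP(=O)(CC#C[Si](C)(C)C)OCC | starting material
16 | tert-butyl{2-methoxy-4-[(1E)-4-(trimethylsilyl)but-1-en-3-yn-1-yl]phenoxy}dimethylsilane | COc1cc(/C=C/C#C[Si](C)(C)C)ccc1O[Si](C)(C)C(C)(C)C | intermediate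
17 | 2-methoxy-4-[(1E)-but-1-en-3-yn-1-yl]phenol | COc1cc(/C=C/C#C)ccc1O | intermediate
18 | (6S)-6-[(1R,2R,5S)-2-{4-[(1E)-but-1-en-3-yn-1-yl]-2-methoxyphenoxy}-5-hydroxy-4-methylcyclohex-3-en-1-yl]-2-methylhept-2-en-4-one | C#C/C=C/c1ccc(O[C@H]2C=C(C)[C@@H](O)C[C@@H]2[C@@H](C)CC(=O)C=C(C)C)c(OC)c1 | intermediate
19 | coniferaldehyde ((2E)-3-(4-hydroxy-3-methoxyphenyl)prop-2-enal) | COc1cc(/C=C/C=O)ccc1O | starting material
20 | (1E,2E)-3-(4-hydroxy-3-methoxyphenyl)prop-2-enal oxime | COc1cc(/C=C/C=N/O)ccc1O | intermediate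
21 | (1Z,2E)-N-hydroxy-3-(4-hydroxy-3-methoxyphenyl)prop-2-enimidoyl chloride | COc1cc(/C=C/C(Cl)=N/O)ccc1O | intermediate
22 | (2E)-3-(4-hydroxy-3-methoxyphenyl)prop-2-enenitrile N-oxide | COc1cc(/C=C/C#[N+][O-])ccc1O | intermediate
23 | (6S)-6-[(1R,2R,5S)-5-hydroxy-2-{4-[(E)-2-{3-[(E)-2-(4-hydroxy-3-methoxyphenyl)ethenyl]-1,2-oxazol-5-yl}ethenyl]-2-methoxyphenoxy}-4-methylcyclohex-3-en-1-yl]-2-methylhept-2-en-4-one | COc1cc(/C=C/c2cc(/C=C/c3ccc(O[C@H]4C=C(C)[C@@H](O)C[C@@H]4[C@@H](C)CC(=O)C=C(C)C)c(OC)c3)on2)ccc1O | intermediate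
24 | (1E,4Z,6E)-5-amino-7-(4-hydroxy-3-methoxyphenyl)-1-[4-{[(1R,4S,6R)-4-hydroxy-3-methyl-6-[(2S)-6-methyl-4-oxohept-5-en-2-yl]cyclohex-2-en-1-yl]oxy}-3-methoxyphenyl]hepta-1,4,6-trien-3-one | N/C(=C\C(=O)/C=C/c1ccc(O[C@H]2C=C(C)[C@@H](O)C[C@@H]2[C@@H](C)CC(=O)C=C(C)C)c(OC)c1)/C=C/c1ccc(O)c(OC)c1 | intermediate
25 | bisabolocurcumin ether ((1E,4Z,6E)-5-hydroxy-1-(4-hydroxy-3-methoxyphenyl)-7-[4-{[(1R,4S,6R)-4-hydroxy-3-methyl-6-[(2S)-6-methyl-4-oxohept-5-en-2-yl]cyclohex-2-en-1-yl]oxy}-3-methoxyphenyl]hepta-1,4,6-trien-3-one) | COc1cc(/C=C/C(=O)/C=C(O)/C=C/c2ccc(O[C@H]3C=C(C)[C@@H](O)C[C@@H]3[C@@H](C)CC(=O)C=C(C)C)c(OC)c2)ccc1O | target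

**Step count**

Total step count: 14. Longest linear sequence: 10 steps (steps 1 to 7, then 11, 13 and 14).

**Steps most likely to fail**

Step 7. The peracid may discriminate poorly between the two faces and deliver oxygen syn to the side chain, may also attack the disubstituted diene alkene, and the acid by-product may open or aromatise the vinyl epoxide. The fallback moves stereocontrol from the substrate to the reagent. It sets out again from 11 and uses a Shi epoxidation: the chiral fructose-derived ketone catalyst, KHSO5 (as 2KHSO5·KHSO4·K2SO4), K2CO3 buffer, MeCN/dimethoxymethane/H2O, 0 °C. The L-fructose-derived enantiomer of the ketone is the one that the spiro transition-state model predicts to deliver oxygen anti to the side chain. The medium is basic, so the epoxide is not exposed to acid. The fallback comes back to the route at 12 and makes no new compound (entry F0).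

Step 13. NCS may chlorinate the electron-rich phenolic ring or the styrene of 20, the nitrile oxide may dimerise to the furoxan, or the dipole may add to a C=C bond. The fallback forms the same C–C bond without a dipole and sets out from 18. Commercial (E)-4-acetoxy-3-methoxycinnamic acid is converted with (COCl)2 and catalytic DMF into (2E)-3-(4-acetoxy-3-methoxyphenyl)prop-2-enoyl chloride F1. An acyl Sonogashira coupling of F1 with 18 (PdCl2(PPh3)2, copper iodide CuI, Et3N, THF, 0 °C, no acyl-transfer catalyst, so that coupling of the acetylide should outpace esterification of the hindered secondary alcohol) should give the cross-conjugated ynone F2. Excess Et2NH in MeOH/THF should add to the alkyne carbon β to the carbonyl and at the same time cleave the aryl acetate, giving the diethylamino enaminone F3. Dilute aqueous oxalic acid should then hydrolyse this tertiary vinylogous amide. The fallback comes back to the route at 25 and bypasses 23 and 24.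

Step 11. The phenoxide may attack the tertiary allyl terminus, the allylpalladium intermediate may undergo β-hydride elimination to a dienol, or the terminal alkyne of 17 may be consumed by the catalyst. The fallback changes the nucleophile and the order of events and sets out from 12 and 13. Vanillin 13, which is more acidic and carries no alkyne, opens epoxide 12 under the same zerovalent palladium catalysis to give the aryl ether aldehyde F4. Horner–Wadsworth–Emmons olefination of F4 with excess lithiated 15 at −78 °C should give the silyl enyne F5. K2CO3 in MeOH then removes the alkynyl silyl group, and the fallback comes back to the route at 18.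

**Further compounds**

F0 | step 7 | none | none
F1 | step 13 | (2E)-3-(4-acetoxy-3-methoxyphenyl)prop-2-enoyl chloride | COc1cc(/C=C/C(Cl)=O)ccc1OC(C)=O
F2 | step 13 | (1E,6E)-1-(4-acetoxy-3-methoxyphenyl)-7-[4-{[(1R,4S,6R)-4-hydroxy-3-methyl-6-[(2S)-6-methyl-4-oxohept-5-en-2-yl]cyclohex-2-en-1-yl]oxy}-3-methoxyphenyl]hepta-1,6-dien-4-yn-3-one | CC(=O)Oc1ccc(/C=C/C(=O)C#C/C=C/c2ccc(O[C@H]3C=C(C)[C@@H](O)C[C@@H]3[C@@H](C)CC(=O)C=C(C)C)c(OC)c2)cc1OC
F3 | step 13 | (1E,4E,6E)-5-(diethylamino)-1-(4-hydroxy-3-methoxyphenyl)-7-[4-{[(1R,4S,6R)-4-hydroxy-3-methyl-6-[(2S)-6-methyl-4-oxohept-5-en-2-yl]cyclohex-2-en-1-yl]oxy}-3-methoxyphenyl]hepta-1,4,6-trien-3-one | COc1cc(/C=C/C(=O)/C=C(\C=C\c2ccc(O[C@H]3C=C(C)[C@@H](O)C[C@@H]3[C@@H](C)CC(=O)C=C(C)C)c(OC)c2)N(CC)CC)ccc1O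
F4 | step 11 | 4-{[(1R,4S,6R)-4-hydroxy-3-methyl-6-[(2S)-6-methyl-4-oxohept-5-en-2-yl]cyclohex-2-en-1-yl]oxy}-3-methoxybenzaldehyde | COc1cc(C=O)ccc1O[C@H]1C=C(C)[C@@H](O)C[C@@H]1[C@@H](C)CC(=O)C=C(C)C
F5 | step 11 | (6S)-6-[(1R,2R,5S)-5-hydroxy-2-{2-methoxy-4-[(1E)-4-(trimethylsilyl)but-1-en-3-yn-1-yl]phenoxy}-4-methylcyclohex-3-en-1-yl]-2-methylhept-2-en-4-one | COc1cc(/C=C/C#C[Si](C)(C)C)ccc1O[C@H]1C=C(C)[C@@H](O)C[C@@H]1[C@@H](C)CC(=O)C=C(C)C
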